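**Overview**

- Cuts: the 5‑O‑methyl group is put back on the target first; ring C is then cut at two neighbouring bonds at once, the aryl ether bond O1‑C8a and the aryl ketone bond C4‑C4a.
- Enabling feature: both bonds sit ortho to each other on ring A and C4a is flanked by the oxygenated C5, so ring A can arrive as a benzyne with a flanking alkoxy group (oxygen nucleophile to C8a, carbanion at C4a). O1, C2 (H, aryl), C3 and the C4 carbonyl together are a 3‑aryl‑3‑hydroxypropanoate.
- Forward: rings A and B are bought as 3,4,5‑trimethoxyphenol and 3',4'‑dimethoxyacetophenone. The phenol becomes an ortho‑silylaryl triflate; the ketone becomes a β‑keto ester, then an (S)‑β‑hydroxy ester and its silyl ether.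
- The aryne annulation joins the two fragments and closes ring C, the only ring that is made; chelation‑directed cleavage of the peri methyl ether then frees the 5‑OH.
- Stereochemistry: C2 is set as the S carbinol by asymmetric hydrogenation of the β‑keto ester; no later step breaks a bond at C2.

Key step: step 7

Remark: flavanone numbering is used (O1, C2, C3, C4, C4a, C5 to C8, C8a; primed locants on ring B), and the SMILES given corresponds to the 2S enantiomer.

**Route**

Step 1
Reactants: 1 3,4,5‑trimethoxyphenol
Product: 2 2‑bromo‑3,4,5‑trimethoxyphenol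
Conditions: NBS (1.0 equiv), CH2Cl2, −78 to 0 °C
Reagents that add atoms: N‑bromosuccinimide, O=C1CCC(=O)N1Br
Why: Electrophilic aromatic bromination of a strongly activated phenol, in which the only two free ring positions are equivalent and ortho to the hydroxyl, so one equivalent of NBS at low temperature should give a single monobromide with little dibromide or quinone.

Step 2
Reactants: 2 2‑bromo‑3,4,5‑trimethoxyphenol
Product: 3 (2‑bromo‑3,4,5‑trimethoxyphenoxy)trimethylsilane
Conditions: HMDS, THF, reflux; evaporate
Reagents that add atoms: hexamethyldisilazane, C[Si](C)(C)N[Si](C)(C)C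
Why: O‑Silylation of a phenol by hexamethyldisilazane, which gives ammonia as the only by‑product, so the crude silyl ether can be used after evaporation.

Step 3
Reactants: 3 (2‑bromo‑3,4,5‑trimethoxyphenoxy)trimethylsilane
Product: 6 3,4,5‑trimethoxy‑2‑(trimethylsilyl)phenyl trifluoromethanesulfonate, via aryllithium 4 (not isolated), via lithium silylphenoxide 5 (not isolated)
Conditions: n‑BuLi, THF, −100 °C; then Tf2O, −100 to −78 °C
Reagents that add atoms: trifluoromethanesulfonic anhydride, O=S(=O)(OS(=O)(=O)C(F)(F)F)C(F)(F)F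
Why: Bromine‑lithium exchange gives aryllithium 4, the silyl group migrates from oxygen to the neighbouring carbanion (retro‑Brook 1,3‑shift) to give phenoxide 5, and Tf2O traps it on oxygen, which is the standard one‑pot entry to ortho‑silylaryl triflates from ortho‑bromophenols.

Step 4
Reactants: 7 3',4'‑dimethoxyacetophenone, 8 dimethyl carbonate
Product: 10 methyl 3‑(3,4‑dimethoxyphenyl)‑3‑oxopropanoate, via sodium enolate 9 (not isolated)
Conditions: NaH, dimethyl carbonate (excess), THF, reflux; then AcOH, H2O
Reagents that add atoms: dimethyl carbonate (compound 8), COC(=O)OC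
Why: Crossed Claisen condensation of the methyl ketone enolate with a carbonate that cannot enolise, driven to completion because the second equivalent of NaH holds the product as its enolate 9 until the acidic quench.

Step 5
Reactants: 10 methyl 3‑(3,4‑dimethoxyphenyl)‑3‑oxopropanoate
Product: 11 methyl (S)‑3‑(3,4‑dimethoxyphenyl)‑3‑hydroxypropanoate
Conditions: [RuCl(p‑cymene)((R)‑BINAP)]Cl (cat.), H2 (10 bar), MeOH, 50 °C
Reagents that add atoms: none
Why: Noyori asymmetric hydrogenation of a β‑keto ester by a divalent ruthenium BINAP catalyst, in which the ester carbonyl chelates the metal and the (R)‑ligand delivers hydride to the face that gives (R)‑3‑hydroxybutanoate from acetoacetate; for an aryl ketone, where aryl outranks CH2CO2Me, that face is the S carbinol, so C2 of the target is set here.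

Step 6
Reactants: 11 methyl (S)‑3‑(3,4‑dimethoxyphenyl)‑3‑hydroxypropanoate
Product: 12 methyl (S)‑3‑(3,4‑dimethoxyphenyl)‑3‑(trimethylsilyloxy)propanoate
Conditions: TMSCl, imidazole, CH2Cl2, 0 °C to rt
Reagents that add atoms: chlorotrimethylsilane, C[Si](C)(C)Cl
Why: Routine O‑silylation of a secondary alcohol, which leaves the stereocenter alone and lets the oxygen enter the annulation without an O‑H bond.

Step 7
Reactants: 6 3,4,5‑trimethoxy‑2‑(trimethylsilyl)phenyl trifluoromethanesulfonate, 12 methyl (S)‑3‑(3,4‑dimethoxyphenyl)‑3‑(trimethylsilyloxy)propanoate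
Product: 16 (S)‑2‑(3,4‑dimethoxyphenyl)‑5,6,7‑trimethoxychroman‑4‑one, via potassium alkoxide 13 (not isolated), via 3,4,5‑trimethoxybenzyne 14 (not isolated), via aryl anion 15 (not isolated)
Conditions: KF, 18‑crown‑6 (added slowly), DME, 0 °C to rt; 6 in slight excess, high dilution
Reagents that add atoms: none
Why: Proposed new method: fluoride removes the trimethylsilyl groups of both partners, so aryne 14 and alkoxide 13 meet in a medium free of O‑H; 13 adds to the aryne carbon remote from the flanking methoxy group, and the aryl anion 15, now ortho to that methoxy group and five atoms from the ester carbonyl, attacks it and expels methoxide. The closest known reaction type is the fluoride‑mediated annulation of arynes with salicylate esters to xanthones (O‑arylation, then intramolecular acyl substitution), together with aryne σ‑insertion into β‑dicarbonyl compounds; an aliphatic β‑oxy ester has not been shown to react this way. Ring C, the only ring formed, closes by 6‑exo‑trig attack of the aryl anion on the ester C=O. No stereocenter is created, and since the new bonds form at the oxygen and at the acyl carbon, the C2‑O bond is never broken and the S configuration cannot change. The step needs attack at the distal aryne carbon, which the flanking C‑O dipole secures by bending and polarising the triple bond, so the flanking methoxy group becomes the C5 oxygen and C8 stays unsubstituted. The ester also has to trap 15 faster than any proton source does, which is why the hydroxyl enters as a silyl ether; the expelled methoxide should be taken up by silicon as MeOSiMe3, releasing the next alkoxide or aryne, before it can open the flavanone to its chalcone and racemise C2.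

Step 8
Reactants: 16 (S)‑2‑(3,4‑dimethoxyphenyl)‑5,6,7‑trimethoxychroman‑4‑one
Product: 18 (S)‑2‑(3,4‑dimethoxyphenyl)‑5‑hydroxy‑6,7‑dimethoxychroman‑4‑one, via dichloroboron chelate 17 (not isolated)
Conditions: BCl3 (1.2 equiv), CH2Cl2, −78 to 0 °C; then H2O
Reagents that add atoms: none
Why: Chelation‑directed ether cleavage, in which BCl3 bridges the C4 carbonyl and the peri 5‑methoxy oxygen in a six‑membered chelate and chloride removes only that methyl group; the other four methyl ethers cannot chelate, and the low temperature should keep the C2‑O1 bond closed so that the S configuration is kept.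

**Compound list**

1 | 3,4,5‑trimethoxyphenol | COc1cc(O)cc(OC)c1OC | starting material
2 | 2‑bromo‑3,4,5‑trimethoxyphenol | COc1cc(O)c(Br)c(OC)c1OC | intermediate
3 | (2‑bromo‑3,4,5‑trimethoxyphenoxy)trimethylsilane | COc1cc(O[Si](C)(C)C)c(Br)c(OC)c1OC | intermediate
4 | [2,3,4‑trimethoxy‑6‑(trimethylsilyloxy)phenyl]lithium (aryllithium, not isolated) | COc1cc(O[Si](C)(C)C)c([Li])c(OC)c1OC | intermediate
5 | lithium 3,4,5‑trimethoxy‑2‑(trimethylsilyl)phenoxide (not isolated) | COc1cc([O-])c([Si](C)(C)C)c(OC)c1OC.[Li+] | intermediate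
6 | 3,4,5‑trimethoxy‑2‑(trimethylsilyl)phenyl trifluoromethanesulfonate | COc1cc(OS(=O)(=O)C(F)(F)F)c([Si](C)(C)C)c(OC)c1OC | intermediate
7 | 3',4'‑dimethoxyacetophenone, 1‑(3,4‑dimethoxyphenyl)ethan‑1‑one | CC(=O)c1ccc(OC)c(OC)c1 | starting material
8 | dimethyl carbonate | COC(=O)OC | starting material
9 | sodium enolate of methyl 3‑(3,4‑dimethoxyphenyl)‑3‑oxopropanoate (not isolated) | COC(=O)C=C([O-])c1ccc(OC)c(OC)c1.[Na+] | intermediate
10 | methyl 3‑(3,4‑dimethoxyphenyl)‑3‑oxopropanoate | COC(=O)CC(=O)c1ccc(OC)c(OC)c1 | intermediate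
11 | methyl (S)‑3‑(3,4‑dimethoxyphenyl)‑3‑hydroxypropanoate | COc1ccc([C@@H](O)CC(=O)OC)cc1OC | intermediate
12 | methyl (S)‑3‑(3,4‑dimethoxyphenyl)‑3‑(trimethylsilyloxy)propanoate | COc1ccc([C@@H](O[Si](C)(C)C)CC(=O)OC)cc1OC | intermediate
13 | potassium (S)‑1‑(3,4‑dimethoxyphenyl)‑3‑methoxy‑3‑oxopropan‑1‑olate (not isolated) | COc1ccc([C@@H]([O-])CC(=O)OC)cc1OC.[K+] | intermediate
14 | 3,4,5‑trimethoxybenzyne, 1,2‑didehydro‑3,4,5‑trimethoxybenzene (not isolated) | COC1=CC#CC(OC)=C1OC | intermediate
15 | potassium 2‑[(S)‑1‑(3,4‑dimethoxyphenyl)‑3‑methoxy‑3‑oxopropoxy]‑4,5,6‑trimethoxybenzenide (aryl anion, not isolated) | COc1ccc([C@@H](Oc2cc(OC)c(OC)c(OC)[c-]2)CC(=O)OC)cc1OC.[K+] | intermediate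
16 | (S)‑2‑(3,4‑dimethoxyphenyl)‑5,6,7‑trimethoxychroman‑4‑one | COc1ccc([C@@H]2CC(=O)c3c(cc(OC)c(OC)c3OC)O2)cc1OC | intermediate
17 | (S)‑5‑(dichloroboranyloxy)‑2‑(3,4‑dimethoxyphenyl)‑6,7‑dimethoxychroman‑4‑one (boron chelate, not isolated) | COc1ccc([C@@H]2CC(=O)c3c(cc(OC)c(OC)c3OB(Cl)Cl)O2)cc1OC | intermediate
18 | (S)‑2‑(3,4‑dimethoxyphenyl)‑5‑hydroxy‑6,7‑dimethoxychroman‑4‑one, (S)‑5‑hydroxy‑6,7,3',4'‑tetramethoxyflavanone | COc1ccc([C@@H]2CC(=O)c3c(cc(OC)c(OC)c3O)O2)cc1OC | target

**Step count and risks**

Total step count: 8. Longest linear sequence: 5 steps (steps 1, 2, 3, 7, 8 from compound 1; the branch from compound 7 through steps 4, 5, 6, 7, 8 is equally long).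

Steps most likely to fail:

1. Step 7. The aryl anion may be quenched by adventitious protons, by a second aryne or by silicon before it reaches the ester. The free alkoxide may also fragment by retro‑aldol cleavage or eliminate, and methoxide that is not scavenged may open the product and erase C2. The fallback uses known chemistry, sets out from keto ester 10 and bromophenol 2, and comes back at 16.
   - Hydrogenation of 10 with the antipodal catalyst [RuCl(p‑cymene)((S)‑BINAP)]Cl would give methyl (R)‑3‑(3,4‑dimethoxyphenyl)‑3‑hydroxypropanoate F1.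
   - MeNH(OMe)·HCl and i‑PrMgCl in THF at −20 °C would convert it into the Weinreb amide (R)‑3‑(3,4‑dimethoxyphenyl)‑3‑hydroxy‑N‑methoxy‑N‑methylpropanamide F2.
   - A Mitsunobu reaction of F2 with 2 (PPh3, DIAD, THF, 0 °C) would form the O1‑C8a ether with inversion, giving (S)‑3‑(2‑bromo‑3,4,5‑trimethoxyphenoxy)‑3‑(3,4‑dimethoxyphenyl)‑N‑methoxy‑N‑methylpropanamide F3.
   - Bromine‑lithium exchange (n‑BuLi, THF, −78 °C) would give the aryllithium [2‑[(S)‑1‑(3,4‑dimethoxyphenyl)‑3‑[methoxy(methyl)amino]‑3‑oxopropoxy]‑4,5,6‑trimethoxyphenyl]lithium F4, which closes ring C on the Weinreb amide (Parham cyclisation) to give 16.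

2. Step 8. The ether cleavage may not stop at the peri position: once O5 is bound to boron, the neighbouring 6‑methoxy group is activated and may be lost as well, giving mixtures. The fallback sets out from 16 and comes back at 18. Both the 5‑ and 6‑methyl ethers would be cleaved on purpose through the aluminium chelate (AlBr3, MeCN, 0 °C to rt) to give (S)‑2‑(3,4‑dimethoxyphenyl)‑5,6‑dihydroxy‑7‑methoxychroman‑4‑one F5. Trimethylsilyldiazomethane in MeOH/toluene would then methylate only the free 6‑OH, because the 5‑OH is hydrogen‑bonded to the carbonyl and too weakly acidic to react under these base‑free conditions.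

3. Step 5. Enantioselection may fall short with the electron‑rich aryl ketone, and the acidic catalyst may ionise the benzylic carbinol. The fallback sets out from 10 and comes back at 11. NaBH4 in MeOH at 0 °C would give racemic methyl 3‑(3,4‑dimethoxyphenyl)‑3‑hydroxypropanoate F6. Kinetic resolution by lipase from Burkholderia cepacia with vinyl acetate in MTBE at 30 °C should acetylate the R enantiomer (the usual preference of this lipase for secondary carbinols with one large and one medium substituent) to methyl (R)‑3‑acetoxy‑3‑(3,4‑dimethoxyphenyl)propanoate F7, leaving 11 to be separated by chromatography.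

**Further compounds**

F1 | step 7 | methyl (R)‑3‑(3,4‑dimethoxyphenyl)‑3‑hydroxypropanoate | COc1ccc([C@H](O)CC(=O)OC)cc1OC
F2 | step 7 | (R)‑3‑(3,4‑dimethoxyphenyl)‑3‑hydroxy‑N‑methoxy‑N‑methylpropanamide | COc1ccc([C@H](O)CC(=O)N(C)OC)cc1OC
F3 | step 7 | (S)‑3‑(2‑bromo‑3,4,5‑trimethoxyphenoxy)‑3‑(3,4‑dimethoxyphenyl)‑N‑methoxy‑N‑methylpropanamide | COc1ccc([C@@H](Oc2cc(OC)c(OC)c(OC)c2Br)CC(=O)N(C)OC)cc1OC
F4 | step 7 | [2‑[(S)‑1‑(3,4‑dimethoxyphenyl)‑3‑[methoxy(methyl)amino]‑3‑oxopropoxy]‑4,5,6‑trimethoxyphenyl]lithium | COc1ccc([C@@H](Oc2cc(OC)c(OC)c(OC)c2[Li])CC(=O)N(C)OC)cc1OC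
F5 | step 8 | (S)‑2‑(3,4‑dimethoxyphenyl)‑5,6‑dihydroxy‑7‑methoxychroman‑4‑one | COc1ccc([C@@H]2CC(=O)c3c(cc(OC)c(O)c3O)O2)cc1OC
F6 | step 5 | methyl 3‑(3,4‑dimethoxyphenyl)‑3‑hydroxypropanoate (racemic) | COc1ccc(C(O)CC(=O)OC)cc1OC
F7 | step 5 | methyl (R)‑3‑acetoxy‑3‑(3,4‑dimethoxyphenyl)propanoate | COc1ccc([C@H](OC(C)=O)CC(=O)OC)cc1OC
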